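**Retrosynthetic overview**

1. Target 19 comes from tribenzyl acid 18 by global hydrogenolysis; 18 comes from arene 15 by ortho-formylation and Pinnick oxidation. The CO2H is introduced last, so the C2′ oxygen never faces an aryl ester and cannot lactonise.
2. 15 comes from homoallylic acetate 10 and benzyl dec-9-enyl ether 13 by cross-metathesis at C4′=C5′ followed by alkene saturation.
3. 10 comes from arylacetaldehyde 5 and allyl unit 6: an asymmetric carbonyl allylation forms C2′–C3′ and sets the only stereocentre (R).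
4. 5 comes from 3,5-bis(benzyloxy)benzaldehyde 1 by one-carbon homologation (Wittig, hydroboration–oxidation, oxidation).
5. No ring is formed; the resorcinol ring is bought in 1.

Assumption: 1, 6, 11 and (+)-Ipc2BOMe (the enantiomer made from (−)-α-pinene) are bought; side-chain carbons are numbered C1′ (benzylic) to C13′, and the target stereocentre C2′ is R.

**Route**

Step 1
Reactants: 1 3,5-bis(benzyloxy)benzaldehyde
Product: 2 [3,5-bis(benzyloxy)phenyl]ethene
Conditions: Ph3PCH3Br, KOtBu, THF, 0 °C to rt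
Reagents that add atoms: methyltriphenylphosphonium bromide, C[P+](c1ccccc1)(c1ccccc1)c1ccccc1.[Br-]
Why: Wittig methylenation of a non-enolisable aryl aldehyde is high-yielding and benzyl ethers are inert to the ylide.

Step 2
Reactants: 2 [3,5-bis(benzyloxy)phenyl]ethene
Product: 4 2-[3,5-bis(benzyloxy)phenyl]ethan-1-ol, via alkylborane 3 (not isolated)
Conditions: 9-BBN, THF, 0 °C to rt; then 3 M NaOH, 30% H2O2, 0 °C to rt
Reagents that add atoms: hydrogen peroxide, OO
Why: Hydroboration–oxidation with 9-BBN gives the anti-Markovnikov primary alcohol from a styrene with >98:2 regioselectivity.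

Step 3
Reactants: 4 2-[3,5-bis(benzyloxy)phenyl]ethan-1-ol
Product: 5 [3,5-bis(benzyloxy)phenyl]acetaldehyde
Conditions: Dess–Martin periodinane, NaHCO3, CH2Cl2, 0 °C to rt; used crude at once
Reagents that add atoms: none
Why: Buffered Dess–Martin oxidation stops at the aldehyde under near-neutral conditions, which limits enolisation and self-aldol of the arylacetaldehyde.

Step 4
Reactants: 5 [3,5-bis(benzyloxy)phenyl]acetaldehyde; 6 allylmagnesium bromide
Product: 9 (2R)-1-[3,5-bis(benzyloxy)phenyl]pent-4-en-2-ol, via allylborane 7 (not isolated), via borinate 8 (not isolated)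
Conditions: 6, (+)-Ipc2BOMe, Et2O, 0 °C to rt; then 5, −78 °C; then 3 M NaOH, 30% H2O2, rt
Reagents that add atoms: none
Why: Brown asymmetric allylboration (carbonyl allylation): allylborane 7, with both Ipc groups from (−)-α-pinene, delivers allyl through a closed chair transition state to the Re face of 5, forming C2′–C3′ and setting C2′ as R (typically ≥92% ee, higher at −100 °C salt-free), and oxidative work-up cleaves borinate 8.

Step 5
Reactants: 9 (2R)-1-[3,5-bis(benzyloxy)phenyl]pent-4-en-2-ol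
Product: 10 (2R)-1-[3,5-bis(benzyloxy)phenyl]pent-4-en-2-yl acetate
Conditions: Ac2O, pyridine, DMAP (cat.), CH2Cl2, 0 °C to rt
Reagents that add atoms: acetic anhydride, CC(=O)OC(C)=O
Why: DMAP-catalysed acylation of the only hydroxyl installs the acetate of the target with retention, and it then serves as the protecting group for the rest of the route.

Step 6
Reactants: 11 dec-9-en-1-ol
Product: 13 benzyl dec-9-en-1-yl ether, via sodium alkoxide 12 (not isolated)
Conditions: NaH, THF/DMF, 0 °C; then BnBr, Bu4NI (cat.), rt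
Reagents that add atoms: benzyl bromide, BrCc1ccccc1
Why: Williamson etherification of a primary alkoxide with benzyl bromide is reliable and gives a hydroxyl protecting group that is removed in the final hydrogenolysis.

Step 7
Reactants: 10 (2R)-1-[3,5-bis(benzyloxy)phenyl]pent-4-en-2-yl acetate; 13 benzyl dec-9-en-1-yl ether
Product: 14 (2R)-1-[3,5-bis(benzyloxy)phenyl]-13-(benzyloxy)tridec-4-en-2-yl acetate (E/Z mixture)
Conditions: Grubbs II (5 mol%), 13 (3 equiv), CH2Cl2, 40 °C
Reagents that add atoms: none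
Why: Olefin cross-metathesis between two unhindered terminal alkenes is driven by excess 13 and loss of ethene, and the E/Z ratio is irrelevant because the alkene is saturated next.

Step 8
Reactants: 14 (2R)-1-[3,5-bis(benzyloxy)phenyl]-13-(benzyloxy)tridec-4-en-2-yl acetate
Product: 15 (2R)-1-[3,5-bis(benzyloxy)phenyl]-13-(benzyloxy)tridecan-2-yl acetate
Conditions: H2 (1–3 atm), RhCl(PPh3)3 (10 mol%), PhH/EtOH 1:1, rt
Reagents that add atoms: none
Why: Homogeneous hydrogenation with Wilkinson's catalyst saturates the disubstituted alkene without cleaving benzyl ethers or moving the alkene into an allylic-acetate position.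

Step 9
Reactants: 15 (2R)-1-[3,5-bis(benzyloxy)phenyl]-13-(benzyloxy)tridecan-2-yl acetate
Product: 17 (2R)-1-[3,5-bis(benzyloxy)-2-formylphenyl]-13-(benzyloxy)tridecan-2-yl acetate, via iminium chloride 16 (not isolated)
Conditions: POCl3, DMF, 0 °C to 65 °C; then aq. NaOAc, rt
Reagents that add atoms: N,N-dimethylformamide, CN(C)C=O; water, O
Why: Vilsmeier–Haack formylation attacks the activated ring position ortho to the side chain and ortho/para to the two benzyloxy groups (the site between the two OBn groups is shielded), and acetate-buffered hydrolysis of iminium 16 leaves the ester and ethers intact.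

Step 10
Reactants: 17 (2R)-1-[3,5-bis(benzyloxy)-2-formylphenyl]-13-(benzyloxy)tridecan-2-yl acetate
Product: 18 2-[(2R)-2-acetoxy-13-(benzyloxy)tridecyl]-4,6-bis(benzyloxy)benzoic acid
Conditions: NaClO2, NaH2PO4, 2-methyl-2-butene, t-BuOH/THF/H2O, 0 °C to rt
Reagents that add atoms: sodium chlorite, [Na+].[O-]Cl=O
Why: Pinnick oxidation converts the hindered electron-rich aldehyde to the acid at pH about 4, with 2-methyl-2-butene scavenging HOCl so the ring is not chlorinated and the acetate is not hydrolysed.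

Step 11
Reactants: 18 2-[(2R)-2-acetoxy-13-(benzyloxy)tridecyl]-4,6-bis(benzyloxy)benzoic acid
Product: 19 2-[(2R)-2-acetoxy-13-hydroxytridecyl]-4,6-dihydroxybenzoic acid
Conditions: H2 (1 atm), 10% Pd/C, EtOAc/EtOH, rt
Reagents that add atoms: none
Why: Neutral room-temperature hydrogenolysis removes the two aryl and one alkyl benzyl ethers while the homobenzylic acetate, the acid and the stereocentre are untouched.

**Compound list**

1 | 3,5-bis(benzyloxy)benzaldehyde | O=Cc1cc(OCc2ccccc2)cc(OCc2ccccc2)c1 | starting material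
2 | [3,5-bis(benzyloxy)phenyl]ethene | C=Cc1cc(OCc2ccccc2)cc(OCc2ccccc2)c1 | intermediate
3 | 9-{2-[3,5-bis(benzyloxy)phenyl]ethyl}-9-borabicyclo[3.3.1]nonane | C(Cc1cc(OCc2ccccc2)cc(OCc2ccccc2)c1)B1C2CCCC1CCC2 | intermediate
4 | 2-[3,5-bis(benzyloxy)phenyl]ethan-1-ol | OCCc1cc(OCc2ccccc2)cc(OCc2ccccc2)c1 | intermediate
5 | [3,5-bis(benzyloxy)phenyl]acetaldehyde | O=CCc1cc(OCc2ccccc2)cc(OCc2ccccc2)c1 | intermediate
6 | allylmagnesium bromide | C=CC[Mg]Br | starting material
7 | (+)-B-allyldiisopinocampheylborane (both Ipc groups from (−)-α-pinene) | C=CCB([C@H]1C[C@H]2C[C@@H]([C@@H]1C)C2(C)C)[C@H]1C[C@H]2C[C@@H]([C@@H]1C)C2(C)C | intermediate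
8 | diisopinocampheylborinate of (2R)-1-[3,5-bis(benzyloxy)phenyl]pent-4-en-2-ol | O([C@H](CC=C)Cc1cc(OCc2ccccc2)cc(OCc2ccccc2)c1)B([C@H]1C[C@H]2C[C@@H]([C@@H]1C)C2(C)C)[C@H]1C[C@H]2C[C@@H]([C@@H]1C)C2(C)C | intermediate
9 | (2R)-1-[3,5-bis(benzyloxy)phenyl]pent-4-en-2-ol | O[C@H](CC=C)Cc1cc(OCc2ccccc2)cc(OCc2ccccc2)c1 | intermediate
10 | (2R)-1-[3,5-bis(benzyloxy)phenyl]pent-4-en-2-yl acetate | CC(=O)O[C@H](CC=C)Cc1cc(OCc2ccccc2)cc(OCc2ccccc2)c1 | intermediate
11 | dec-9-en-1-ol | C=CCCCCCCCCO | starting material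
12 | sodium dec-9-en-1-olate | C=CCCCCCCCC[O-].[Na+] | intermediate
13 | benzyl dec-9-en-1-yl ether | C=CCCCCCCCCOCc1ccccc1 | intermediate
14 | (2R)-1-[3,5-bis(benzyloxy)phenyl]-13-(benzyloxy)tridec-4-en-2-yl acetate (E/Z mixture; E drawn) | CC(=O)O[C@H](C/C=C/CCCCCCCCOCc1ccccc1)Cc1cc(OCc2ccccc2)cc(OCc2ccccc2)c1 | intermediate
15 | (2R)-1-[3,5-bis(benzyloxy)phenyl]-13-(benzyloxy)tridecan-2-yl acetate | CC(=O)O[C@H](CCCCCCCCCCCOCc1ccccc1)Cc1cc(OCc2ccccc2)cc(OCc2ccccc2)c1 | intermediate
16 | {2-[(2R)-2-acetoxy-13-(benzyloxy)tridecyl]-4,6-bis(benzyloxy)benzylidene}dimethyliminium chloride | CC(=O)O[C@H](CCCCCCCCCCCOCc1ccccc1)Cc1cc(OCc2ccccc2)cc(OCc2ccccc2)c1C=[N+](C)C.[Cl-] | intermediate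
17 | (2R)-1-[3,5-bis(benzyloxy)-2-formylphenyl]-13-(benzyloxy)tridecan-2-yl acetate | CC(=O)O[C@H](CCCCCCCCCCCOCc1ccccc1)Cc1cc(OCc2ccccc2)cc(OCc2ccccc2)c1C=O | intermediate
18 | 2-[(2R)-2-acetoxy-13-(benzyloxy)tridecyl]-4,6-bis(benzyloxy)benzoic acid | CC(=O)O[C@H](CCCCCCCCCCCOCc1ccccc1)Cc1cc(OCc2ccccc2)cc(OCc2ccccc2)c1C(=O)O | intermediate
19 | 2-[(2R)-2-acetoxy-13-hydroxytridecyl]-4,6-dihydroxybenzoic acid | CC(=O)O[C@H](CCCCCCCCCCCO)Cc1cc(O)cc(O)c1C(=O)O | target

**Step count and risks**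

Total steps: 11. Longest linear sequence: 10 steps (1 → 2 → 4 → 5 → 9 → 10 → 14 → 15 → 17 → 18 → 19); step 6 is a one-step side branch.

Step 4 (asymmetric allylboration) may give low ee or yield because 5 is an enolisable, self-condensing aldehyde. The fallback sets out from 5 and comes back at 9, taking the stereocentre from an epoxide resolution instead. Aldehyde 5 is treated with ICH2Cl and MeLi·LiBr (THF, −78 °C to rt) to give, through lithium 1-[3,5-bis(benzyloxy)phenyl]-3-chloropropan-2-olate F1, racemic 2-[3,5-bis(benzyloxy)benzyl]oxirane F2. Jacobsen hydrolytic kinetic resolution with (S,S)-(salen)Co(III)OAc (0.5 mol%, 0.55 equiv H2O, THF, rt) leaves (2S)-2-[3,5-bis(benzyloxy)benzyl]oxirane F3 in >99% ee and removes the other enantiomer as (2R)-3-[3,5-bis(benzyloxy)phenyl]propane-1,2-diol F4; the catalyst hand is quoted from memory and should be confirmed on the first run. Opening F3 at its terminal carbon with vinylmagnesium bromide and CuI (10 mol%, THF, −30 °C) gives 9 without touching the stereocentre.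

Step 7 (cross-metathesis) may give statistical mixtures or stall. The fallback sets out from 10 and comes back at 15, replacing metathesis and step 8 by an sp3–sp3 coupling. Hydroboration of 10 with 9-BBN (THF, 0 °C to rt) gives (2R)-1-[3,5-bis(benzyloxy)phenyl]-5-(9-borabicyclo[3.3.1]nonan-9-yl)pentan-2-yl acetate F5. Without isolation it is coupled with [(8-bromooctyl)oxy]methylbenzene F6 (from commercial 8-bromooctan-1-ol, benzyl trichloroacetimidate and TfOH cat.) under Fu alkyl–alkyl Suzuki conditions (Pd(OAc)2, PCy3, K3PO4·H2O, THF, rt) to give 15 directly.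

Step 9 (Vilsmeier formylation) may be sluggish, and the hindered aldehyde 17 may oxidise poorly in step 10. The fallback sets out from 15 and comes back at 19, introducing the carboxyl by halogenation and carbonylation. NBS (MeCN, 0 °C) gives (2R)-1-[3,5-bis(benzyloxy)-2-bromophenyl]-13-(benzyloxy)tridecan-2-yl acetate F7. Palladium-catalysed benzyloxycarbonylation (Pd(OAc)2, Xantphos, CO 1 atm, BnOH, Et3N, toluene, 100 °C) gives benzyl 2-[(2R)-2-acetoxy-13-(benzyloxy)tridecyl]-4,6-bis(benzyloxy)benzoate F8. Hydrogenolysis (H2, 10% Pd/C, EtOAc, rt) removes all four benzyl groups to give 19.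

**Further compounds**

F1 | step 4 | lithium 1-[3,5-bis(benzyloxy)phenyl]-3-chloropropan-2-olate (racemic) | [Li+].[O-]C(CCl)Cc1cc(OCc2ccccc2)cc(OCc2ccccc2)c1
F2 | step 4 | rac-2-[3,5-bis(benzyloxy)benzyl]oxirane | C1OC1Cc1cc(OCc2ccccc2)cc(OCc2ccccc2)c1
F3 | step 4 | (2S)-2-[3,5-bis(benzyloxy)benzyl]oxirane | C1O[C@H]1Cc1cc(OCc2ccccc2)cc(OCc2ccccc2)c1
F4 | step 4 | (2R)-3-[3,5-bis(benzyloxy)phenyl]propane-1,2-diol | OC[C@H](O)Cc1cc(OCc2ccccc2)cc(OCc2ccccc2)c1
F5 | step 7 | (2R)-1-[3,5-bis(benzyloxy)phenyl]-5-(9-borabicyclo[3.3.1]nonan-9-yl)pentan-2-yl acetate | CC(=O)O[C@H](CCCB1C2CCCC1CCC2)Cc1cc(OCc2ccccc2)cc(OCc2ccccc2)c1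
F6 | step 7 | [(8-bromooctyl)oxy]methylbenzene | BrCCCCCCCCOCc1ccccc1
F7 | step 9 | (2R)-1-[3,5-bis(benzyloxy)-2-bromophenyl]-13-(benzyloxy)tridecan-2-yl acetate | CC(=O)O[C@H](CCCCCCCCCCCOCc1ccccc1)Cc1cc(OCc2ccccc2)cc(OCc2ccccc2)c1Br
F8 | step 9 | benzyl 2-[(2R)-2-acetoxy-13-(benzyloxy)tridecyl]-4,6-bis(benzyloxy)benzoate | CC(=O)O[C@H](CCCCCCCCCCCOCc1ccccc1)Cc1cc(OCc2ccccc2)cc(OCc2ccccc2)c1C(=O)OCc1ccccc1
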